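## Analysis of the target

Compound 18 is a flavone: a benzene ring A fused to a 4-pyranone ring C, with a 4-methoxyphenyl ring B on C2. It has no stereocentre and no other element of chirality, so nothing stereochemical has to be set in the final molecule. Ring A is hexasubstituted: C5, C6 and C8 carry methoxy groups, C7 a free hydroxyl, C8a the ring oxygen O1 and C4a the C4 carbonyl, so five neighbouring ring carbons bear oxygen. Ring C carries one more methoxy group at C3. The sensitive points are:
- the 7-OH, which must be told apart from four methyl ethers;
- the 5-OMe peri to the carbonyl, which chelating Lewis acids such as BCl3 remove first;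
- the pyranone C2, which hot alkoxide attacks with ring opening.

The difficulty therefore lies in laying down a fully and unsymmetrically oxygenated ring A and in freeing one oxygen at the end, not in the heterocycle as such. The strategy rests on reading ring C as the union of two pieces. One is the heterodiene O1=C8a–C4a=C4, an o-quinone methide of ring A. The other is the C2=C3 double bond of a bis-enol ether that already holds ring B on C2 and the methoxy group on C3.

## Retrosynthetic reasoning

**18 ⇒ 17.** Only the O7–CH2Ph bond is cut. A benzyl ether is chosen because it can be removed at the end without a Lewis acid (which would attack the 5-methoxy group) and without base (which would open the pyranone). The forward step must cleave the benzylic C–O bond by hydrogenolysis and leave the conjugated C2=C3 bond alone.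

**17 ⇒ 16.** The C4 carbonyl is taken back to a CH2 group. This lets ring C be built at a lower oxidation level, where C4 is simply the methylene end of a heterodiene. The forward step must oxidise a CH2 that is both benzylic to ring A and allylic to the C2=C3 enol ether, in the presence of the benzyl ether.

**16 ⇒ 15.** The C2=C3 double bond is traced to a 2-methoxy ketal with hydrogen on C3. C2 carries O1, a methoxy group and ring B, so the ketal ionises easily and the forward elimination is simple. It also removes both stereocentres of 15, so their configuration does not matter for the target.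

**15 ⇒ 14 + 13, and 14 ⇒ 8 (key disconnection).** The bonds C3–C4 and O1–C2 are cut. This divides the molecule into its two natural halves: ring A with C4 and O1, and a two-carbon unit carrying ring B and the C3 methoxy group. No C–C bond has to be forged onto the crowded ring A at the stage of the heterocycle. The o-quinone methide 14 cannot be stored and is traced to the salicyl alcohol 8 by dehydration. The forward step must generate 14 in the presence of 13 and capture it with the correct regiochemistry.

**13 ⇒ 11 ⇒ 9 + 10.** The enol O–CH3 bond is cut to the enolate 12 of ketone 11. The aryl–carbonyl bond of 11 is cut to the arene 9 and the acid chloride 10. The forward steps are a para-selective acylation and an O-selective alkylation of an enolate.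

**8 ⇒ 7 ⇒ 6.** The hydroxymethyl group comes from a formyl group, and the free phenol from a methyl ether. Aldehyde 6 has a mirror plane through C1 and C4, so its two ortho methoxy groups are equivalent and removal of either gives 7. The formyl group is the chelating handle that singles out an ortho methoxy group. This is why the carbon is introduced at the aldehyde level. A route through a symmetric dihydric phenol and its statistical monoalkylation was set aside for this reason.

**6 ⇒ 4 ⇒ 3 ⇒ 2 ⇒ 1.** The formyl carbon is cut from the single ring C–H of 4, which lies between two methoxy groups and is the most acidic position (lithiated intermediate 5). The two new C–O bonds of 4 are cut to the C–Br bonds of 3. The bromines of 3 go in by electrophilic substitution at the two positions of 2 that are para to a methoxy group. Compound 2 is the benzyl ether of 1, so the future 7-oxygen is differentiated from the first step on.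

## Alternatives that were turned down

**Alternative 1:** late double methoxylation of a flavone.
- Disconnection: the C6–OMe and C8–OMe bonds of A1 (the same compound as 17) are cut back to the 6,8-dibromide A2, whose ring A is only 5,7-dioxygenated.
- Forward key step: A2 is heated with a methoxide base and a monovalent copper halide in a dipolar aprotic solvent, and both aryl C–O bonds form in one operation.
- For: the 5,7-dioxygenated flavonol skeleton is the most accessible flavonoid core. C6 and C8 are its most nucleophilic positions, so A2 arises by simple bromination. Ring C needs no redox adjustment. If the core is bought, this route is shorter than the chosen one, and on step count it is the stronger.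
- Against: hot methoxide meets an intact 3-alkoxy pyranone, which it can open at C2. Both bromides are flanked on two sides (C6 by 5-OMe and 7-OBn, C8 by 7-OBn and O1), so exchange is slow and reductive loss of bromine competes. The resulting mono-methoxy and debrominated flavones would be hard to separate from A1. Placing a methyl on the chelated 5-OH and a benzyl on the 7-OH of the core also costs protecting steps.
- Comparison: the chosen route uses the same copper-mediated exchange, but on the simple benzene 3. There no base-labile ring is present and each bromine has only one ortho neighbour. The price is a late oxidation at C4.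

**Alternative 2:** ring A built onto a preformed pyranone.
- Disconnection: the C8–C8a and C5–C6 bonds of ring A are cut. The ketone A5 supplies C6, C7 and C8. The pyranone A4 supplies C8a (its methylsulfanyl-bearing carbon), C4a and C5 (its ester carbon).
- Forward key step: under a methoxide base the enolate of A5 displaces the methylsulfanyl group of A4 by addition–elimination. Its second α-carbon then closes onto the ester in a Claisen condensation, and enolisation gives the aromatic ring of A3.
- For: it is highly convergent and places the C6 and C8 methoxy groups without any halogenation or copper chemistry. It needs no late oxidation. On the positional security of the ring A oxygens it is stronger than the chosen route.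
- Against: A3 has both 5-OH and 7-OH free, whereas the target needs 5-OMe with 7-OH free. The chelated 5-OH is the less reactive of the two, so a protect, methylate and deprotect sequence on the flavone is unavoidable. A4 is not simple to make and offers three electrophilic sites to the enolate (the aryl-bearing ring carbon, the ester and the methylsulfanyl carbon). A5 can also condense with itself.
- Comparison: the chosen route differentiates O7 in its first step and spends no protecting-group step on the finished heterocycle.

**Alternative 3:** aryne insertion.
- Disconnection: O1–C8a, C4–C4a and O1–C2 are cut. Ring A comes from the aryne released from the silyl triflate A7, and C2–C4 with ring B from the acid A8.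
- Forward key step: fluoride releases the aryne from A7. The carboxylate oxygen of A8 adds at the aryne carbon remote from the flanking methoxy group (C8a). The aryl anion at C4a takes over the acyl group. The phenoxide then closes ring C at C2 by addition–elimination with loss of the β-methoxy group, giving A6.
- For: ring C arrives at the correct oxidation level under mild conditions with the C3 methoxy group in place. The single flanking methoxy group directs the aryne addition. No late oxidation is needed, and on this point it is stronger than the chosen route.
- Against: A6 has hydrogen at C8. The two aryne carbons become C4a and C8a, and a fifth oxygen on the aryne would remove the regiocontrol. The 8-methoxy group would therefore have to be installed by bromination and copper-mediated exchange on the flavone, with the problems named under Alternative 1. A7 needs several steps of regiodefined silylation and triflation on a differentiated trioxygenated phenol. Protonation of the aryl anion can outrun the acyl shift. A8 is a hindered, tetrasubstituted acrylic acid.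
- Comparison: the step count is comparable. The chosen route carries all five ring A oxygens in precursor 8, so nothing is substituted on the heterocycle.

Key step: step 9

## Route

Remark on the chemistry (assumption): 15 is formed and carried as a racemate, and its SMILES shows one enantiomer of the cis pair. Z in 12 and 13 means that the two oxygen substituents lie on the same side of the double bond.

Step 1
Reactants: 1 2,6-dimethoxyphenol
Product: 2 2-(benzyloxy)-1,3-dimethoxybenzene
Conditions: BnBr, K2CO3, DMF, 60 °C
Reagents that add atoms: benzyl bromide, BrCc1ccccc1
Why: Williamson ether synthesis on a hindered but acidic phenol; the benzyl group marks the future 7-oxygen and withstands base, organolithium and copper chemistry.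

Step 2
Reactants: 2 2-(benzyloxy)-1,3-dimethoxybenzene
Product: 3 3-(benzyloxy)-1,5-dibromo-2,4-dimethoxybenzene
Conditions: NBS (2.2 equiv), MeCN, 0 to 40 °C, dark
Reagents that add atoms: N-bromosuccinimide, O=C1CCC(=O)N1Br
Why: Electrophilic aromatic bromination; each bromine enters para to one outer methoxy group and ortho to the other, while the position para to the benzyloxy group stays free because that central alkoxy group is twisted out of conjugation by its two neighbours.

Step 3
Reactants: 3 3-(benzyloxy)-1,5-dibromo-2,4-dimethoxybenzene
Product: 4 3-(benzyloxy)-1,2,4,5-tetramethoxybenzene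
Conditions: NaOMe (excess, in MeOH), CuBr (cat.), DMF, 110 °C
Reagents that add atoms: sodium methoxide, [Na+].[O-]C
Why: Ullmann-type ether synthesis (methoxide exchange of aryl bromides under monovalent copper); each bromide has only one ortho substituent and the substrate has no base-sensitive group.

Step 4
Reactants: 4 3-(benzyloxy)-1,2,4,5-tetramethoxybenzene
Product: 6 4-(benzyloxy)-2,3,5,6-tetramethoxybenzaldehyde, via aryllithium 5 (not isolated)
Conditions: n-BuLi, THF, 0 °C; then DMF, 0 °C to rt; H2O
Reagents that add atoms: N,N-dimethylformamide, CN(C)C=O
Why: Directed ortho-metalation followed by formylation; the only ring hydrogen lies between two methoxy groups, which both coordinate lithium and acidify it, so deprotonation there outruns attack at the benzylic CH2 of the protecting group.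

Step 5
Reactants: 6 4-(benzyloxy)-2,3,5,6-tetramethoxybenzaldehyde
Product: 7 4-(benzyloxy)-2-hydroxy-3,5,6-trimethoxybenzaldehyde
Conditions: MgI2·OEt2 (1.5 equiv), PhMe–Et2O, 60 °C; aqueous work-up
Reagents that add atoms: none
Why: Chelation-controlled demethylation ortho to a carbonyl group: magnesium bridges the formyl oxygen and an ortho methoxy oxygen and iodide removes that methyl by SN2. The two ortho methoxy groups are equivalent by symmetry so one product results, and the magnesium phenoxide chelate formed protects the second one; the benzyl ether has no carbonyl neighbour.

Step 6
Reactants: 7 4-(benzyloxy)-2-hydroxy-3,5,6-trimethoxybenzaldehyde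
Product: 8 3-(benzyloxy)-6-(hydroxymethyl)-2,4,5-trimethoxyphenol
Conditions: NaBH4, THF–MeOH, 0 °C; pH 7 buffer
Reagents that add atoms: none
Why: Hydride reduction of an aldehyde; neutral work-up and no heating, because acid or heat would already trigger dehydration of this electron-rich salicyl alcohol.

Step 7
Reactants: 9 anisole; 10 methoxyacetyl chloride
Product: 11 2-methoxy-1-(4-methoxyphenyl)ethan-1-one
Conditions: AlCl3 (1.1 equiv), CH2Cl2, 0 °C to rt; ice, dilute HCl
Reagents that add atoms: none
Why: Friedel–Crafts acylation, para-selective on anisole; kept cold and short so that the Lewis acid does not cleave the methyl ethers.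

Step 8
Reactants: 11 2-methoxy-1-(4-methoxyphenyl)ethan-1-one
Product: 13 (Z)-1-(1,2-dimethoxyethenyl)-4-methoxybenzene, via potassium enolate 12 (not isolated)
Conditions: KN(SiMe3)2, THF–DMPU, −78 °C; then Me2SO4, −78 to 0 °C; chromatography on Et3N-treated silica
Reagents that add atoms: dimethyl sulfate, COS(=O)(=O)OC
Why: O-alkylation of a potassium enolate by a hard methylating agent in a dipolar aprotic medium; the enolate has its oxygen and the α-methoxy group cis (the α-methoxy group avoids the aryl group), and this geometry is carried into 13.

Step 9
Reactants: 8 3-(benzyloxy)-6-(hydroxymethyl)-2,4,5-trimethoxyphenol; 13 (Z)-1-(1,2-dimethoxyethenyl)-4-methoxybenzene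
Product: 15 racemic (2S*,3R*)-7-(benzyloxy)-2,3,5,6,8-pentamethoxy-2-(4-methoxyphenyl)chromane, via o-quinone methide 14 (not isolated)
Conditions: 13 (3 equiv), PhMe, 150 °C, sealed tube, Ar
Reagents that add atoms: none
Why: On heating, 8 loses water by an intramolecular 1,4-elimination (the phenolic proton passes to the benzylic hydroxyl through a six-membered array) and gives the o-quinone methide 14, an electron-poor 1-oxadiene whose exocyclic CH2 is the electrophilic end. 14 and the electron-rich alkene 13 then combine in an inverse-electron-demand hetero-Diels–Alder reaction, the known thermal capture of o-quinone methides by enol ethers that gives 2-alkoxychromans. Ring C is closed by this [4+2] cycloaddition, with both new bonds (C3–C4 and O1–C2) made in one pericyclic event and the C–C bond forming ahead of the C–O bond; should the process become stepwise, the phenoxide closes onto the C2 oxocarbenium ion in a 6-endo manner with the same result. The regiochemistry needed is CH(OMe) of 13 to the methylene of 14, and the polarisation of 13 secures it: attack through that carbon leaves the developing positive charge on the carbon bearing both a methoxy and the 4-methoxyphenyl group, while the reverse orientation would leave it on a carbon with one donor only. The two new stereocentres C2 and C3 are set relative to each other by suprafacial addition across the Z double bond, so the two methoxy groups come out cis; there is no control of absolute configuration, 15 is racemic, and with C4 unsubstituted no endo/exo issue arises. The chemoselectivity needed is capture of 14 by 13 ahead of self-addition of 14, served by the excess of 13 and by ring A having no free position at which a second phenol could be alkylated. Both stereocentres are removed in step 10, so any loss of stereochemical integrity here has no consequence.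

Step 10
Reactants: 15 racemic (2S*,3R*)-7-(benzyloxy)-2,3,5,6,8-pentamethoxy-2-(4-methoxyphenyl)chromane
Product: 16 7-(benzyloxy)-3,5,6,8-tetramethoxy-2-(4-methoxyphenyl)-4H-chromene
Conditions: PPTS (5 mol %), PhMe, 80 °C, 4 Å molecular sieves
Reagents that add atoms: none
Why: Acid-catalysed E1 elimination from a mixed ketal: the C2 methoxy group ionises to an oxocarbenium ion stabilised by O1 and ring B, and loss of H3 gives the conjugated enol ether; anhydrous conditions prevent hydrolytic ring opening.

Step 11
Reactants: 16 7-(benzyloxy)-3,5,6,8-tetramethoxy-2-(4-methoxyphenyl)-4H-chromene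
Product: 17 7-(benzyloxy)-3,5,6,8-tetramethoxy-2-(4-methoxyphenyl)-4H-chromen-4-one
Conditions: pyridinium dichromate (0.3 equiv), t-BuOOH (5 equiv, in decane), Celite, PhH, 10 °C to rt
Reagents that add atoms: tert-butyl hydroperoxide, CC(C)(C)OO
Why: Radical allylic and benzylic oxidation by hexavalent chromium with tert-butyl hydroperoxide: hydrogen abstraction at C4 gives a radical stabilised by ring A and by the C2=C3 enol ether, the C4 peroxide forms and collapses to the ketone. The CH2 of the benzyl ether is activated by one aryl group only and should react more slowly, and the product is a stable vinylogous ester.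

Step 12
Reactants: 17 7-(benzyloxy)-3,5,6,8-tetramethoxy-2-(4-methoxyphenyl)-4H-chromen-4-one
Product: 18 7-hydroxy-3,5,6,8-tetramethoxy-2-(4-methoxyphenyl)-4H-chromen-4-one
Conditions: H2 (1 atm), 10% Pd/C, EtOAc–MeOH, rt
Reagents that add atoms: none
Why: Hydrogenolysis of a benzyl aryl ether over palladium on carbon; the tetrasubstituted, conjugated C2=C3 bond and the methyl ethers are untouched at atmospheric pressure.

## Compound list

1 | 2,6-dimethoxyphenol | COc1cccc(OC)c1O | starting material
2 | 2-(benzyloxy)-1,3-dimethoxybenzene | COc1cccc(OC)c1OCc1ccccc1 | intermediate
3 | 3-(benzyloxy)-1,5-dibromo-2,4-dimethoxybenzene | COc1c(Br)cc(Br)c(OC)c1OCc1ccccc1 | intermediate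
4 | 3-(benzyloxy)-1,2,4,5-tetramethoxybenzene | COc1cc(OC)c(OC)c(OCc2ccccc2)c1OC | intermediate
5 | [4-(benzyloxy)-2,3,5,6-tetramethoxyphenyl]lithium | [Li]c1c(OC)c(OC)c(OCc2ccccc2)c(OC)c1OC | intermediate
6 | 4-(benzyloxy)-2,3,5,6-tetramethoxybenzaldehyde | O=Cc1c(OC)c(OC)c(OCc2ccccc2)c(OC)c1OC | intermediate
7 | 4-(benzyloxy)-2-hydroxy-3,5,6-trimethoxybenzaldehyde | O=Cc1c(O)c(OC)c(OCc2ccccc2)c(OC)c1OC | intermediate
8 | 3-(benzyloxy)-6-(hydroxymethyl)-2,4,5-trimethoxyphenol | OCc1c(O)c(OC)c(OCc2ccccc2)c(OC)c1OC | intermediate
9 | anisole | COc1ccccc1 | starting material
10 | methoxyacetyl chloride | COCC(=O)Cl | starting material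
11 | 2-methoxy-1-(4-methoxyphenyl)ethan-1-one | COCC(=O)c1ccc(OC)cc1 | intermediate
12 | potassium (Z)-2-methoxy-1-(4-methoxyphenyl)ethen-1-olate | [K+].[O-]/C(=C\OC)c1ccc(OC)cc1 | intermediate
13 | (Z)-1-(1,2-dimethoxyethenyl)-4-methoxybenzene | CO/C=C(\OC)c1ccc(OC)cc1 | intermediate
14 | 3-(benzyloxy)-2,4,5-trimethoxy-6-methylidenecyclohexa-2,4-dien-1-one | C=C1C(=O)C(OC)=C(OCc2ccccc2)C(OC)=C1OC | intermediate
15 | racemic (2S*,3R*)-7-(benzyloxy)-2,3,5,6,8-pentamethoxy-2-(4-methoxyphenyl)chromane (methoxy groups at C2 and C3 cis) | CO[C@@H]1Cc2c(OC)c(OC)c(OCc3ccccc3)c(OC)c2O[C@@]1(OC)c1ccc(OC)cc1 | intermediate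
16 | 7-(benzyloxy)-3,5,6,8-tetramethoxy-2-(4-methoxyphenyl)-4H-chromene | COC1=C(c2ccc(OC)cc2)Oc2c(C1)c(OC)c(OC)c(OCc3ccccc3)c2OC | intermediate
17 | 7-(benzyloxy)-3,5,6,8-tetramethoxy-2-(4-methoxyphenyl)-4H-chromen-4-one | COc1ccc(-c2oc3c(OC)c(OCc4ccccc4)c(OC)c(OC)c3c(=O)c2OC)cc1 | intermediate
18 | 7-hydroxy-3,5,6,8-tetramethoxy-2-(4-methoxyphenyl)-4H-chromen-4-one | COc1ccc(-c2oc3c(OC)c(O)c(OC)c(OC)c3c(=O)c2OC)cc1 | target

## Step count and least certain steps

Total step count: 12. Longest linear sequence: 10 steps (steps 1–6 and 9–12). The branch to 13 has 2 steps (steps 7 and 8).

**Step 9 (key step).** The o-quinone methide may add to itself through its exocyclic double bond, or take water back up, faster than it is captured by the hindered trisubstituted alkene. The water released may also hydrolyse the enol ether at 150 °C. Early loss of methanol from the adduct would be harmless, since step 10 does the same.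
Fallback: generate 14 by an anionic route at low temperature. It sets out from 7. Boc2O with catalytic DMAP converts the phenol into 5-(benzyloxy)-2-formyl-3,4,6-trimethoxyphenyl tert-butyl carbonate F1. Reduction of the aldehyde with BH3·THF at 0 °C gives 5-(benzyloxy)-2-(hydroxymethyl)-3,4,6-trimethoxyphenyl tert-butyl carbonate F2. F2 is then treated with t-BuMgCl at −78 °C in the presence of 13. The magnesium alkoxide takes over the carbonate group and the phenoxide expels it, so 14 forms slowly and cold and is trapped by 13. The fallback returns to the route at 15.

**Step 11.** The oxidant may attack the electron-rich C2=C3 enol ether (oxidative cleavage, or peroxide capture at C2 instead of C4). Adventitious acid and water may open ring C by hydrolysis. The benzylic CH2 of the protecting group may also be oxidised.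
Fallback: an ionic oxidation by hydride abstraction in place of the radical one. It sets out from 16. DDQ (2.2 equiv) in wet dioxane removes hydride from C4 and gives 7-(benzyloxy)-3,5,6,8-tetramethoxy-2-(4-methoxyphenyl)chromenylium 2,3-dichloro-5,6-dicyano-4-hydroxyphenolate F3. Water adds reversibly, and the C4 adduct is racemic 7-(benzyloxy)-3,5,6,8-tetramethoxy-2-(4-methoxyphenyl)-4H-chromen-4-ol F4. A second hydride abstraction from F4 is irreversible and drains the equilibrium to the ketone. The fallback returns at 17.

**Step 8.** Methylation may occur at the enolate carbon instead of oxygen, and the enol ether may hydrolyse during isolation.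
Fallback: make the enol ether by elimination from a ketal. It sets out from 11. HC(OMe)3 in MeOH with catalytic TsOH gives 1-methoxy-4-(1,1,2-trimethoxyethyl)benzene F5. TMSOTf with iPr2NEt at 0 °C then removes one methoxy group and the adjacent hydrogen. The fallback returns at 13. The alkene geometry obtained is not critical, because step 10 removes both stereocentres.

**Step 5.** The benzyl ether, flanked by two methoxy groups, may be cleaved in competition with the ortho methyl ether, or the chelation-driven cleavage may stall.
Fallback: remove both groups and put the benzyl group back selectively. It sets out from 6. Excess BCl3 in CH2Cl2 at −78 to 0 °C cleaves the benzyl ether and one ortho methyl ether and gives 2,4-dihydroxy-3,5,6-trimethoxybenzaldehyde F6. BnBr (1 equiv) with KHCO3 in DMF then alkylates only the 4-hydroxyl, which is the more acidic one, whereas the 2-hydroxyl is held in a hydrogen bond to the formyl group. The fallback returns at 7.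

**Step 3.** Reductive loss of bromine, or incomplete exchange of the second bromide on this electron-rich ring, would give mixtures of arenes with too few oxygens.
Fallback: introduce the two oxygens one at a time through boron, which bypasses 4 and 6. It sets out from 3.
- Bromine–lithium exchange with n-BuLi (1 equiv, −78 °C), then B(OMe)3 and H2O2/NaOH, gives 3-(benzyloxy)-5-bromo-2,4-dimethoxyphenol F7.
- MeI with K2CO3 gives 3-(benzyloxy)-1-bromo-2,4,5-trimethoxybenzene F8.
- The same exchange, borate and oxidation sequence gives 3-(benzyloxy)-2,4,5-trimethoxyphenol F9.
- Magnesium-mediated ortho-formylation (MgCl2, Et3N, paraformaldehyde, MeCN, reflux) places the formyl group at the only free ring position, which is ortho to the hydroxyl.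

The fallback returns at 7.

## Further compounds

F1 | step 9 | 5-(benzyloxy)-2-formyl-3,4,6-trimethoxyphenyl tert-butyl carbonate | O=Cc1c(OC(=O)OC(C)(C)C)c(OC)c(OCc2ccccc2)c(OC)c1OC
F2 | step 9 | 5-(benzyloxy)-2-(hydroxymethyl)-3,4,6-trimethoxyphenyl tert-butyl carbonate | OCc1c(OC(=O)OC(C)(C)C)c(OC)c(OCc2ccccc2)c(OC)c1OC
F3 | step 11 | 7-(benzyloxy)-3,5,6,8-tetramethoxy-2-(4-methoxyphenyl)chromenylium 2,3-dichloro-5,6-dicyano-4-hydroxyphenolate | COc1ccc(-c2[o+]c3c(OC)c(OCc4ccccc4)c(OC)c(OC)c3cc2OC)cc1.[O-]c1c(Cl)c(Cl)c(O)c(C#N)c1C#N
F4 | step 11 | racemic 7-(benzyloxy)-3,5,6,8-tetramethoxy-2-(4-methoxyphenyl)-4H-chromen-4-ol | COC1=C(c2ccc(OC)cc2)Oc2c(C1O)c(OC)c(OC)c(OCc3ccccc3)c2OC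
F5 | step 8 | 1-methoxy-4-(1,1,2-trimethoxyethyl)benzene | COCC(OC)(OC)c1ccc(OC)cc1
F6 | step 5 | 2,4-dihydroxy-3,5,6-trimethoxybenzaldehyde | O=Cc1c(O)c(OC)c(O)c(OC)c1OC
F7 | step 3 | 3-(benzyloxy)-5-bromo-2,4-dimethoxyphenol | Oc1cc(Br)c(OC)c(OCc2ccccc2)c1OC
F8 | step 3 | 3-(benzyloxy)-1-bromo-2,4,5-trimethoxybenzene | COc1cc(Br)c(OC)c(OCc2ccccc2)c1OC
F9 | step 3 | 3-(benzyloxy)-2,4,5-trimethoxyphenol | COc1cc(O)c(OC)c(OCc2ccccc2)c1OC
A1 | alternative 1 | 7-(benzyloxy)-3,5,6,8-tetramethoxy-2-(4-methoxyphenyl)-4H-chromen-4-one | COc1ccc(-c2oc3c(OC)c(OCc4ccccc4)c(OC)c(OC)c3c(=O)c2OC)cc1
A2 | alternative 1 | 7-(benzyloxy)-6,8-dibromo-3,5-dimethoxy-2-(4-methoxyphenyl)-4H-chromen-4-one | COc1ccc(-c2oc3c(Br)c(OCc4ccccc4)c(Br)c(OC)c3c(=O)c2OC)cc1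
A3 | alternative 2 | 5,7-dihydroxy-3,6,8-trimethoxy-2-(4-methoxyphenyl)-4H-chromen-4-one | COc1ccc(-c2oc3c(OC)c(O)c(OC)c(O)c3c(=O)c2OC)cc1
A4 | alternative 2 | methyl 5-methoxy-6-(4-methoxyphenyl)-2-(methylsulfanyl)-4-oxo-4H-pyran-3-carboxylate | COC(=O)c1c(SC)oc(-c2ccc(OC)cc2)c(OC)c1=O
A5 | alternative 2 | 1,3-dimethoxypropan-2-one | COCC(=O)COC
A6 | alternative 3 | 7-(benzyloxy)-3,5,6-trimethoxy-2-(4-methoxyphenyl)-4H-chromen-4-one | COc1ccc(-c2oc3cc(OCc4ccccc4)c(OC)c(OC)c3c(=O)c2OC)cc1
A7 | alternative 3 | 5-(benzyloxy)-3,4-dimethoxy-2-(trimethylsilyl)phenyl trifluoromethanesulfonate | COc1c(OC)c(OCc2ccccc2)cc(OS(=O)(=O)C(F)(F)F)c1[Si](C)(C)C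
A8 | alternative 3 | (Z)-2,3-dimethoxy-3-(4-methoxyphenyl)prop-2-enoic acid | CO/C(=C(\OC)C(O)=O)c1ccc(OC)cc1
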